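(The readings stem from a simulated flask for an exercise, noise included.)

In a one-step world, starting material falls along one exponential whose constant follows the catalyst present, and the question is how far these flasks can be treated that way.

| setting | Friday's | Wednesday's | flask |
|---|---|---|---|
| starting material | 0.043 M | 0.068 M | 0.031 M |
| reagent | 1.05 equiv (fed, over 12 min) | 1.05 equiv (fed, over 12 min) | 1.05 equiv (fed, over 12 min) |
| free catalyst | 0.089 mol% | 0.089 mol% | 0.089 mol% |
| remark | run made earlier; the fed solution adds 0.25 times the starting volume | run made earlier; the fed solution adds 0.25 times the starting volume | the fed solution adds 0.25 times the starting volume |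
| time |  |  | 40 min |

- Friday's (time / min: starting material / %, side product / %): 12.0: 67, 3; 25.0: 32, 7; 40.0: 10, 6; 50.0: 4, 6
- Wednesday's (time / min: starting material / %, side product / %): 12.0: 54, 2; 25.0: 21, 6; 40.0: 4, 7; 50.0: 2, 6

(standard deviation of a reading: 1.5 percentage points)

- concentration of starting material at 40 min, in M
- concentration of side product at 40 min, in M
- concentration of released group at 40 min, in M

- amounts are per litre of the starting volume; all of the dose is in the solution fed

*What can be frozen?* These recipes share the loading, the equivalents and the feed, so the catalyst present goes with the charge. If its working share is frozen, the decay is pseudo-first-order, with a constant proportional to the charge.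

*What does that predict?* Friday's run, with 10% left from 0.043 M, gives 53.5 M⁻¹, and Wednesday's run, with 4% left from 0.068 M, gives 47.3 M⁻¹. Their mean, 50.4 M⁻¹, is the charge constant: the logarithm of charged over left at 40 min, divided by the starting concentration.

*But those two values differ. Is that a trend?* I don't read it as one: Wednesday's reading of 4% carries a scatter of 1.5 percentage points, and the logarithm of so small a reading is loose.

*And this flask?* At 0.031 M the charge constant leaves 20.9%. The feed swells the volume by a factor 1.25, so I commit to c(starting material) = 0.00519 M. Taking side product at Friday's 6% gives c(side product) = 0.00149 M. I assume one released group for each starting material consumed other than into side product, which gives c(released group) = 0.0181 M.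

The forecast gives 0.005 M, 0.0019 M and 0.025 M, on an apparent power of the concentration which, in its words, “makes sense since catalyst scales with the charge”. Its first value lies near mine, and its other two stand higher than mine.

The flask gives 0.00456 M, 0.00128 M and 0.0177 M.

    reagent + free catalyst → catalyst intermediate A (k = 2800 M⁻¹ s⁻¹)
    catalyst intermediate A → released group + catalyst intermediate B (k = 4.90 s⁻¹)
    starting material + catalyst intermediate B ⇌ catalyst intermediate C (K = 62.0 M⁻¹, k = 70.0 M⁻¹ s⁻¹)
    catalyst intermediate C ⇌ catalyst intermediate D (K = 3.30, k = 3.10 s⁻¹)
    catalyst intermediate D ⇌ free catalyst + target (K = 0.0580 M, k = 2.70 s⁻¹)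
    starting material + released group → side product (k = 0.00490 M⁻¹ s⁻¹)

This flask has not come to rest at 40 min: 18% of its starting material and 27% of its reagent are still there, unbound. Its own charge constant is 54.6 M⁻¹, close to 50.4 M⁻¹. A neighbour flask charged with 0.053 M, on the same equivalents and loading, is reckoned by 50.4 M⁻¹ to keep 6.92% at 40 min, and it keeps 6.5% unbound. Left until 400 min, this flask holds c(starting material) = 1.44 × 10⁻¹³ M, c(side product) rises from 0.00128 M to 0.00171 M, and c(released group) rises from 0.0177 M to 0.0214 M.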